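**Assumptions.** The SMILES is read as the all-trans, C2-symmetric (2R,3S,4S,5R) isomer, and that is the compound made. The catalyst enantiomer in Step 4 assumes the usual syn sense of dynamic kinetic resolution for α-carbon-substituted aryl β-keto esters; this sense is not established for this substrate.

## Retrosynthetic overview

1. (+)-Neoolivil (10) comes from LiAlH4 reduction of the all-trans tetrahydrofuran-3,4-diester 9, with no stereochemical change.
2. The tetrahydrofuran ring of 9 is formed last, by acidic methanolysis and benzylic SN1 ring closure of the C2-symmetric bis-γ-lactone 7.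
3. The two lactone rings of 7 form first, from a double asymmetric transfer hydrogenation with dynamic kinetic resolution of the symmetric, stereochemically labile 2,3-diaroylsuccinate 6. This key step sets all four stereocentres.
4. Diketone 6 comes from oxidative enolate homodimerisation (C8–C8′ bond) of β-keto ester 5.
5. β-Keto ester 5 comes from acetovanillone (1) by MOM protection and Claisen C-acylation with dimethyl carbonate.

## Route

**Step 1**
Reactants: 1, acetovanillone (4′-hydroxy-3′-methoxyacetophenone); 2, chloromethyl methyl ether
Product: 3, 1-[3-methoxy-4-(methoxymethoxy)phenyl]ethan-1-one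
Conditions: MOMCl, i-Pr2NEt, CH2Cl2, 0 °C → rt
Reagents that add atoms: chloromethyl methyl ether, COCCl
Why: Phenol O-alkylation (MOM ether formation) masks the phenol against base and iodine in Steps 2–3, and the group is removed for free by the acid in Step 5.

**Step 2**
Reactants: 3, MOM-protected acetovanillone; 4, dimethyl carbonate
Product: 5, methyl 3-[3-methoxy-4-(methoxymethoxy)phenyl]-3-oxopropanoate
Conditions: NaH (2.5 equiv), (MeO)2CO (4 equiv), THF, reflux; AcOH quench
Reagents that add atoms: dimethyl carbonate, COC(=O)OC
Why: Crossed Claisen condensation of the methyl ketone enolate with a non-enolisable carbonate is driven by irreversible deprotonation of the β-keto ester product.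

**Step 3**
Reactants: 5, β-keto ester (2 equiv)
Product: 6, dimethyl 2,3-bis[3-methoxy-4-(methoxymethoxy)benzoyl]succinate (meso/dl mixture, used as such)
Conditions: NaH (1.05 equiv), THF, 0 °C; I2 (0.5 equiv), 0 °C → rt; Na2S2O3 work-up (no acid)
Reagents that add atoms: none
Why: Knorr-type oxidative homocoupling of a β-keto ester enolate (α-iodination, then SN2 by a second enolate) forms the C8–C8′ bond; the new stereocentres are labile and deliberately left uncontrolled.

**Step 4 (key step)**
Reactants: 6, dimethyl 2,3-diaroylsuccinate
Product: 7, (1R,4R,5R,8R)-4,8-bis[3-methoxy-4-(methoxymethoxy)phenyl]-3,7-dioxabicyclo[3.3.0]octane-2,6-dione (cis-fused bis-γ-lactone, both aryl groups exo)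
Conditions: RuCl(p-cymene)[(R,R)-TsDPEN] (4 mol%), HCO2H/Et3N (5:2), DMF, 40 °C, 48 h; then PPTS (cat.), PhMe, 60 °C to complete lactonisation
Reagents that add atoms: none (formic acid supplies hydrogen only)
Why: Proposed new method: a two-directional Noyori–Ikariya transfer hydrogenation with dynamic kinetic resolution, in which Et3N keeps both α-centres of the meso/dl diketone epimerising while the (R,R)-catalyst gives each aryl ketone the (R)-carbinol with syn-selective relay to the adjacent α-carbon, so the symmetric mixture converges on the (7R,8R,8′R,7′R)-diol, whose syn γ-hydroxy esters close to the cis-fused bis-lactone; the closest known reaction is the single transfer-hydrogenation/DKR/lactonisation of α-substituted aryl β-keto esters (2-acylsuccinates to paraconates), and double reaction of a bifunctional substrate should raise ee by diverting mismatched material into a separable meso-type diastereomer.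

**Step 5**
Reactants: 7, bis-lactone; 8, methanol
Product: 9, dimethyl (2R,3R,4R,5R)-2,5-bis(4-hydroxy-3-methoxyphenyl)tetrahydrofuran-3,4-dicarboxylate (all-trans)
Conditions: HCl (from AcCl, ~1 M) in dry MeOH, 0 °C → 50 °C; NaHCO3 work-up
Reagents that add atoms: methanol, CO
Why: Acid-catalysed lactone methanolysis followed by SN1 cycloetherification through a p-hydroxybenzyl cation (MOM groups are lost in the same pot) gives the tetrahydrofuran; C3/C4 are not touched and keep the Step 4 configuration, while the benzylic C2/C5 centres close reversibly to the thermodynamic all-trans arrangement, so any carbinol epimers from Step 4 converge.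

**Step 6**
Reactants: 9, tetrahydrofuran diester
Product: 10, (+)-neoolivil, (2R,3S,4S,5R)-2,5-bis(4-hydroxy-3-methoxyphenyl)-3,4-bis(hydroxymethyl)tetrahydrofuran
Conditions: LiAlH4 (6 equiv), THF, 0 °C → rt; Rochelle salt work-up
Reagents that add atoms: none
Why: Hydride reduction of both esters to primary alcohols leaves the benzylic ether ring and all four stereocentres untouched (the free phenols only consume hydride as phenoxides); the descriptor change at C3/C4 from R to S is a priority change only.

Steps 4 and 5 can be telescoped: any uncyclised hydroxy ester from Step 4 gives the same product 9 in Step 5.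

## Compound list

1 | acetovanillone | CC(=O)c1ccc(O)c(OC)c1 | starting material
2 | chloromethyl methyl ether | COCCl | starting material
3 | 1-[3-methoxy-4-(methoxymethoxy)phenyl]ethan-1-one | CC(=O)c1ccc(OCOC)c(OC)c1 | intermediate
4 | dimethyl carbonate | COC(=O)OC | starting material
5 | methyl 3-[3-methoxy-4-(methoxymethoxy)phenyl]-3-oxopropanoate | COC(=O)CC(=O)c1ccc(OCOC)c(OC)c1 | intermediate
6 | dimethyl 2,3-bis[3-methoxy-4-(methoxymethoxy)benzoyl]succinate (meso/dl) | COC(=O)C(C(=O)c1ccc(OCOC)c(OC)c1)C(C(=O)OC)C(=O)c1ccc(OCOC)c(OC)c1 | intermediate
7 | (1R,4R,5R,8R)-4,8-bis[3-methoxy-4-(methoxymethoxy)phenyl]-3,7-dioxabicyclo[3.3.0]octane-2,6-dione | O=C1O[C@@H](c2ccc(OCOC)c(OC)c2)[C@H]3[C@@H]1[C@H](c4ccc(OCOC)c(OC)c4)OC3=O | intermediate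
8 | methanol | CO | starting material (reagent/solvent)
9 | dimethyl (2R,3R,4R,5R)-2,5-bis(4-hydroxy-3-methoxyphenyl)tetrahydrofuran-3,4-dicarboxylate | COc1cc([C@@H]2O[C@@H](c3ccc(O)c(OC)c3)[C@H](C(=O)OC)[C@H]2C(=O)OC)ccc1O | intermediate
10 | (+)-neoolivil | COc1cc([C@@H]2O[C@@H](c3ccc(O)c(OC)c3)[C@H](CO)[C@H]2CO)ccc1O | target

## Summary

Total steps: 6. Longest linear sequence: 6.

Steps most likely to fail, each with a fallback that changes the approach:

1. **Step 4 (double transfer hydrogenation with DKR).** Risks are the wrong or a poor syn/anti sense, a sluggish second reduction of the electron-rich hindered ketone, and Paal–Knorr furan formation. If the relay turns out anti, (R,R)-catalyst would deliver the wrong enantiomer and the (S,S)-catalyst must be used instead. Fallback: separate the stereo-setting from the coupling. Reduce the simple β-keto ester 5 by single transfer hydrogenation to the enantiopure β-hydroxy ester, then form C8–C8′ by oxidative homocoupling of its Fráter–Seebach dianion (LDA, then I2 or CuCl2). The carbinol relays its configuration to C8, and the carbinol enantiomer is chosen to match the anti sense of that relay.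

2. **Step 5 (bis-lactone to tetrahydrofuran).** Risks are Friedel–Crafts closure of the benzylic cation onto the other guaiacyl ring (aryltetralin or aryldihydronaphthalene), E1 loss to a benzylidene succinate, and persistent 7-OMe open-chain ethers. Fallback: reverse the order of reduction and ring closure. Reduce 7 with LiAlH4 to the tetraol, protect the two primary alcohols selectively (TBDPSCl), cyclodehydrate the benzylic 1,4-diol under mild conditions (cat. BF3·OEt2 or MsCl/Et3N), then remove the silyl and MOM groups. The primary-OH protection blocks the competing furofuran (pinoresinol-type) closure.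

3. **Step 3 (oxidative homodimerisation).** Risks are C–O coupling, over-iodination and cyclisation of the 1,4-diketone to dihydrofuran or furan. Fallback: form the two C7–C8 bonds on a pre-formed C8–C8′ unit instead. Doubly C-acylate the bis-enolate (or bis-silyl ketene acetal) of dimethyl succinate with 3-methoxy-4-(methoxymethoxy)benzoyl chloride or imidazolide, which gives 6 from succinate plus a vanillic acid derivative.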